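**Plan**
Ring numbering used below: C1 = quaternary carbon (CH2OH, homofarnesyl), C2 = CH (hydroxypropyl), C3 = alkylidene carbon, C4/C5 = CH2, C6 = methyl carbinol.
Cuts, in retrosynthetic order: enal ⇐ allylic alcohol; exocyclic C3=C ⇐ 1,4-hydrogenation of a C3=C4/2-propenyl diene ⇐ C4–OH; C6–CH3; ring bond C1–C2 (ring expansion); C1–C6 (alkenyl addition); C2–allyl and C3–alkenyl (three-component coupling).
Enabling feature: HOCH2–C1(quaternary)–C6(=O) in the six-membered ring is the product pattern of a semipinacol shift; a cyclopentanol (C6, C2, C3, C4, C5) carrying epoxide carbon C1 on C6 expands when ring bond C6–C2 migrates to C1.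
Forward: (R)-4-silyloxycyclopentenone → trisubstituted cyclopentanone → tertiary allylic alcohol (farnesylacetone supplies C1, the CH2OH carbon and the side chain) → epoxide → cyclohexanone → methyl carbinol → diene → exocyclic alkene → side-chain alcohol → enal.
Stereochemistry: C2 from the (R)-silyloxy centre by anti,anti coupling; carbinol and epoxide by anti addition and hydroxyl-directed epoxidation; C1 by stereospecific migration with inversion; C6 by axial methyl addition; enal geometry by s-cis 1,4-hydrogenation; E-alkenes from (E,E)-farnesylacetone.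

Key step: step 6

Remark: (5E,9E)-farnesylacetone is assumed to be bought as the single E,E isomer; TBS = tert-butyldimethylsilyl, TBDPS = tert-butyldiphenylsilyl, Tris = 2,4,6-triisopropylbenzenesulfonyl.

Step 1
Reactants: 1 (5E,9E)-farnesylacetone
Product: 2 (E)-trisylhydrazone of 1
Conditions: TrisNHNH2, HCl (cat.), MeOH, rt
Reagents that add atoms: 2,4,6-triisopropylbenzenesulfonohydrazide, NNS(=O)(=O)c1c(C(C)C)cc(C(C)C)cc1C(C)C
Why: Acid-catalysed hydrazone condensation of a methyl ketone should give the (E)-arenesulfonylhydrazone needed for a Shapiro reaction, and no stereocentre is formed.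

Step 2
Reactants: 3 2-bromoprop-2-en-1-ol
Product: 4 [(2-bromoprop-2-en-1-yl)oxy](tert-butyl)diphenylsilane
Conditions: TBDPSCl, imidazole, CH2Cl2, rt
Reagents that add atoms: tert-butyl(chloro)diphenylsilane, Cl[Si](c1ccccc1)(c1ccccc1)C(C)(C)C
Why: Silyl ether formation on a primary allylic alcohol is routine, and the bulky TBDPS group should survive the later acid cleavage of a secondary TBS ether and resist O-to-C silyl migration in the lithiated reagent.

Step 3
Reactants: 4 [(2-bromoprop-2-en-1-yl)oxy](tert-butyl)diphenylsilane; 5 (R)-4-(tert-butyldimethylsilyloxy)cyclopent-2-en-1-one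
Product: 9 (2R,3S,4R)-2-allyl-4-(TBS-oxy)-3-[3-(TBDPS-oxy)prop-1-en-2-yl]cyclopentan-1-one, via alkenyllithium 6 (not isolated), via lithium zincate 7 (not isolated), via zinc enolate 8 (not isolated)
Conditions: 4, t-BuLi, Et2O, −78 °C; Me2Zn; 5, THF, −78 °C; then allyl iodide, HMPA, −78 to −40 °C
Reagents that add atoms: allyl iodide, C=CCI
Why: Three-component coupling (conjugate addition of a mixed alkenylzincate, then enolate allylation) on a 4-silyloxycyclopentenone should put the alkenyl group anti to the silyloxy group and the allyl group anti to the alkenyl group, which fixes the future C2 as R.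

Step 4
Reactants: 2 (E)-trisylhydrazone of 1; 9 cyclopentanone from step 3
Product: 13 (1S,2R,3S,4R)-2-allyl-4-(TBS-oxy)-3-[3-(TBDPS-oxy)prop-1-en-2-yl]-1-[(5E,9E)-6,10,14-trimethylpentadeca-1,5,9,13-tetraen-2-yl]cyclopentan-1-ol, via dilithio hydrazone 10 (not isolated), via alkenyllithium 11 (not isolated), via alkenylcerium dichloride 12 (not isolated)
Conditions: 2, n-BuLi (2 equiv), THF, −78 to 0 °C; CeCl3, −78 °C; then 9, −78 °C
Reagents that add atoms: none
Why: The Shapiro reaction should give the 2-lithio-1-alkene by deprotonation of the methyl group syn to the sulfonamide, and its weakly basic organocerium derivative should add 1,2 to the ketone anti to the adjacent allyl group, placing the new hydroxyl cis to allyl.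

Step 5
Reactants: 13 tertiary allylic alcohol
Product: 14 (1S,2R,3S,4R)-2-allyl-4-(TBS-oxy)-3-[3-(TBDPS-oxy)prop-1-en-2-yl]-1-{(2R)-2-[(3E,7E)-4,8,12-trimethyltrideca-3,7,11-trien-1-yl]oxiran-2-yl}cyclopentan-1-ol
Conditions: VO(acac)2 (cat.), t-BuOOH, CH2Cl2, 0 °C
Reagents that add atoms: tert-butyl hydroperoxide, CC(C)(C)OO
Why: Hydroxyl-directed epoxidation should pick the allylic alkene over the remote ones, and A(1,2) strain in the directed transition state should place the ring CH2 (C5), not the branched allyl-bearing C2, next to the alkene substituent, so oxygen is delivered to the face that gives the (R)-epoxide.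

Step 6
Reactants: 14 epoxy alcohol
Product: 15 (2S,3R,4S,5R)-3-allyl-5-(TBS-oxy)-4-[3-(TBDPS-oxy)prop-1-en-2-yl]-2-(hydroxymethyl)-2-[(3E,7E)-4,8,12-trimethyltrideca-3,7,11-trien-1-yl]cyclohexan-1-one
Conditions: BF3·OEt2 (0.2 equiv), CH2Cl2, −78 °C
Reagents that add atoms: none
Why: BF3 activates the epoxide, whose C–O bond at the tertiary carbon C1 breaks while the ring bond C6–C2, held anti-periplanar to it, shifts onto C1 and the carbinol carbon C6 becomes the ketone, so the cyclopentane grows by one carbon into the cyclohexanone. The closest known reaction type is the Lewis acid-promoted ring-expanding semipinacol rearrangement of 1-(oxiran-2-yl)cycloalkanols to 2-(hydroxymethyl)cycloalkanones. The six-membered ring is closed by a 1,2-alkyl shift in which C2 attacks the epoxide carbon anti to the leaving oxygen, with inversion at C1 and retention at C2. The new quaternary centre is therefore set by the epoxide configuration, (R)-epoxide giving (S)-C1 with CH2OH cis to the allyl group, while C2 stays R. The step needs migration of C2 in preference to C5 and rearrangement in preference to capture of the developing cation by nearby alkenes; C2 is secondary whereas C5 is deactivated by the adjacent silyloxy-bearing carbon, and the oxygen-assisted concerted shift at −78 °C with catalytic acid should be faster than olefin capture.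

Step 7
Reactants: 15 hydroxy ketone
Product: 16 (1S,2S,3R,4S,5R)-3-allyl-5-(TBS-oxy)-4-[3-(TBDPS-oxy)prop-1-en-2-yl]-2-(hydroxymethyl)-1-methyl-2-[(3E,7E)-4,8,12-trimethyltrideca-3,7,11-trien-1-yl]cyclohexan-1-ol
Conditions: MeLi (3 equiv), CeCl3, THF, −78 °C
Reagents that add atoms: methyllithium, C[Li]
Why: 1,2-Addition of a low-basicity methylcerium reagent should avoid enolisation and retro-aldol cleavage, and in the chair with allyl, alkenyl and silyloxy groups equatorial the axial CH2O–metal group on C1 blocks the equatorial path, so methyl enters axially and the new tertiary hydroxyl ends up cis to the hydroxymethyl group.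

Step 8
Reactants: 16 diol
Product: 17 di-tert-butylsilylene acetal of 16 (silicon bridges the CH2–O and the tertiary O)
Conditions: tBu2Si(OTf)2, 2,6-lutidine, CH2Cl2, 0 °C
Reagents that add atoms: di-tert-butylsilyl bis(trifluoromethanesulfonate), CC(C)(C)[Si](OS(=O)(=O)C(F)(F)F)(OS(=O)(=O)C(F)(F)F)C(C)(C)C
Why: Silylene acetal formation on a cis-disposed 1,3-diol should mask the tertiary alcohol against the later dehydration and is fluoride-labile like the remaining silyl ether.

Step 9
Reactants: 17 silylene acetal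
Product: 18 secondary alcohol (17 with the ring OTBS replaced by OH)
Conditions: PPTS, EtOH, 50 °C
Reagents that add atoms: none
Why: Acid-catalysed solvolysis should cleave the TBS ether selectively, since the TBDPS ether and the silylene acetal are much more stable to mild acid.

Step 10
Reactants: 18 secondary alcohol
Product: 19 conjugated diene (ring C3=C4 bearing the 3-(TBDPS-oxy)prop-1-en-2-yl group on C3)
Conditions: Burgess reagent, toluene, 60 °C
Reagents that add atoms: none
Why: Burgess dehydration is a syn elimination through the sulfamate ester, and the cis hydrogen on C3 (tertiary, allylic) should be lost in preference to the cis hydrogen on C5, giving the conjugated 1,3-diene.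

Step 11
Reactants: 19 diene
Product: 20 (Z)-alkylidene compound (exocyclic C3=C(CH3)CH2OTBDPS, CH2O group cis to C2)
Conditions: (naphthalene)Cr(CO)3 (cat.), H2 (50 atm), THF, 45 °C
Reagents that add atoms: none
Why: Arene–Cr(CO)3-catalysed 1,4-hydrogenation runs through the η4-s-cis diene complex, so the two diene termini (C4 and the new methyl) should end up cis on the tetrasubstituted double bond, which puts the silyloxymethyl group cis to C2, while isolated alkenes are not reduced.

Step 12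
Reactants: 20 alkylidene compound
Product: 22 primary alcohol (allyl converted into 3-hydroxypropyl), via alkylborane 21 (not isolated)
Conditions: 9-BBN, THF, 0 °C to rt; then NaOH, H2O2, 0 °C
Reagents that add atoms: hydrogen peroxide, OO
Why: Hydroboration–oxidation with bulky 9-BBN should select the monosubstituted terminal alkene over the tri- and tetrasubstituted ones and give the anti-Markovnikov alcohol.

Step 13
Reactants: 22 primary alcohol
Product: 23 tetraol (2Z)-allylic alcohol, all silicon groups removed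
Conditions: Bu4NF, THF, rt
Reagents that add atoms: none
Why: Fluoride-mediated desilylation should remove the TBDPS ether and the silylene acetal in one operation.

Step 14
Reactants: 23 tetraol
Product: 24 target, (2Z)-2-[(2R,3S,4S)-4-hydroxy-3-(hydroxymethyl)-2-(3-hydroxypropyl)-4-methyl-3-[(3E,7E)-4,8,12-trimethyltrideca-3,7,11-trien-1-yl]cyclohexylidene]propanal
Conditions: MnO2, CH2Cl2, rt
Reagents that add atoms: none
Why: MnO2 oxidation is selective for allylic alcohols, so only the allylic primary hydroxyl should become the aldehyde, with the saturated primary and tertiary hydroxyls untouched and the alkene geometry retained.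

**Compound list**
1 | (5E,9E)-6,10,14-trimethylpentadeca-5,9,13-trien-2-one (farnesylacetone) | CC(C)=CCC/C(C)=C/CC/C(C)=C/CCC(C)=O | starting material
2 | (E)-2,4,6-triisopropylbenzenesulfonylhydrazone of 1 | CC(C)=CCC/C(C)=C/CC/C(C)=C/CC/C(C)=N/NS(=O)(=O)c1c(C(C)C)cc(C(C)C)cc1C(C)C | intermediate
3 | 2-bromoprop-2-en-1-ol | OCC(Br)=C | starting material
4 | [(2-bromoprop-2-en-1-yl)oxy](tert-butyl)diphenylsilane | C=C(Br)CO[Si](c1ccccc1)(c1ccccc1)C(C)(C)C | intermediate
5 | (R)-4-(tert-butyldimethylsilyloxy)cyclopent-2-en-1-one | O=C1C=C[C@H](O[Si](C)(C)C(C)(C)C)C1 | starting material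
6 | [3-(tert-butyldiphenylsilyloxy)prop-1-en-2-yl]lithium | [Li]C(=C)CO[Si](c1ccccc1)(c1ccccc1)C(C)(C)C | intermediate
7 | lithium [3-(tert-butyldiphenylsilyloxy)prop-1-en-2-yl]dimethylzincate | [Li+].C[Zn-](C)C(=C)CO[Si](c1ccccc1)(c1ccccc1)C(C)(C)C | intermediate
8 | lithium dimethylzinc enolate of (3S,4R)-3-[3-(TBDPS-oxy)prop-1-en-2-yl]-4-(TBS-oxy)cyclopentanone (alkenyl anti to OTBS) | [Li+].C[Zn-](C)OC1=C[C@@H](C(=C)CO[Si](c2ccccc2)(c2ccccc2)C(C)(C)C)[C@H](O[Si](C)(C)C(C)(C)C)C1 | intermediate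
9 | (2R,3S,4R)-2-allyl-4-(tert-butyldimethylsilyloxy)-3-[3-(tert-butyldiphenylsilyloxy)prop-1-en-2-yl]cyclopentan-1-one | O=C1[C@H](CC=C)[C@@H](C(=C)CO[Si](c2ccccc2)(c2ccccc2)C(C)(C)C)[C@H](O[Si](C)(C)C(C)(C)C)C1 | intermediate
10 | dilithium C,N-dianion of hydrazone 2 | CC(C)=CCC/C(C)=C/CC/C(C)=C/CCC([CH2-])=N[N-]S(=O)(=O)c1c(C(C)C)cc(C(C)C)cc1C(C)C.[Li+].[Li+] | intermediate
11 | [(5E,9E)-6,10,14-trimethylpentadeca-1,5,9,13-tetraen-2-yl]lithium | CC(C)=CCC/C(C)=C/CC/C(C)=C/CCC(=C)[Li] | intermediate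
12 | dichloro[(5E,9E)-6,10,14-trimethylpentadeca-1,5,9,13-tetraen-2-yl]cerium | CC(C)=CCC/C(C)=C/CC/C(C)=C/CCC(=C)[Ce](Cl)Cl | intermediate
13 | (1S,2R,3S,4R)-2-allyl-4-(TBS-oxy)-3-[3-(TBDPS-oxy)prop-1-en-2-yl]-1-[(5E,9E)-6,10,14-trimethylpentadeca-1,5,9,13-tetraen-2-yl]cyclopentan-1-ol (OH cis to allyl) | CC(C)=CCC/C(C)=C/CC/C(C)=C/CCC(=C)[C@@]1(O)[C@H](CC=C)[C@@H](C(=C)CO[Si](c2ccccc2)(c2ccccc2)C(C)(C)C)[C@H](O[Si](C)(C)C(C)(C)C)C1 | intermediate
14 | (1S,2R,3S,4R)-2-allyl-4-(TBS-oxy)-3-[3-(TBDPS-oxy)prop-1-en-2-yl]-1-{(2R)-2-[(3E,7E)-4,8,12-trimethyltrideca-3,7,11-trien-1-yl]oxiran-2-yl}cyclopentan-1-ol | CC(C)=CCC/C(C)=C/CC/C(C)=C/CC[C@@]1(CO1)[C@@]2(O)[C@H](CC=C)[C@@H](C(=C)CO[Si](c3ccccc3)(c3ccccc3)C(C)(C)C)[C@H](O[Si](C)(C)C(C)(C)C)C2 | intermediate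
15 | (2S,3R,4S,5R)-3-allyl-5-(TBS-oxy)-4-[3-(TBDPS-oxy)prop-1-en-2-yl]-2-(hydroxymethyl)-2-[(3E,7E)-4,8,12-trimethyltrideca-3,7,11-trien-1-yl]cyclohexan-1-one | CC(C)=CCC/C(C)=C/CC/C(C)=C/CC[C@@]1(CO)[C@H](CC=C)[C@@H](C(=C)CO[Si](c2ccccc2)(c2ccccc2)C(C)(C)C)[C@H](O[Si](C)(C)C(C)(C)C)CC1=O | intermediate
16 | (1S,2S,3R,4S,5R)-3-allyl-5-(TBS-oxy)-4-[3-(TBDPS-oxy)prop-1-en-2-yl]-2-(hydroxymethyl)-1-methyl-2-[(3E,7E)-4,8,12-trimethyltrideca-3,7,11-trien-1-yl]cyclohexan-1-ol (tertiary OH cis to CH2OH) | CC(C)=CCC/C(C)=C/CC/C(C)=C/CC[C@@]1(CO)[C@H](CC=C)[C@@H](C(=C)CO[Si](c2ccccc2)(c2ccccc2)C(C)(C)C)[C@H](O[Si](C)(C)C(C)(C)C)C[C@]1(C)O | intermediate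
17 | di-tert-butylsilylene acetal of diol 16 | CC(C)=CCC/C(C)=C/CC/C(C)=C/CC[C@@]1(CO[Si]2(C(C)(C)C)C(C)(C)C)[C@H](CC=C)[C@@H](C(=C)CO[Si](c3ccccc3)(c3ccccc3)C(C)(C)C)[C@H](O[Si](C)(C)C(C)(C)C)C[C@]1(C)O2 | intermediate
18 | secondary alcohol from 17 (ring OTBS cleaved; OH cis to the hydrogen on C3) | CC(C)=CCC/C(C)=C/CC/C(C)=C/CC[C@@]1(CO[Si]2(C(C)(C)C)C(C)(C)C)[C@H](CC=C)[C@@H](C(=C)CO[Si](c3ccccc3)(c3ccccc3)C(C)(C)C)[C@H](O)C[C@]1(C)O2 | intermediate
19 | conjugated diene (ring C3=C4 with 3-(TBDPS-oxy)prop-1-en-2-yl on C3) | CC(C)=CCC/C(C)=C/CC/C(C)=C/CC[C@@]1(CO[Si]2(C(C)(C)C)C(C)(C)C)[C@H](CC=C)C(C(=C)CO[Si](c3ccccc3)(c3ccccc3)C(C)(C)C)=CC[C@]1(C)O2 | intermediate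
20 | (Z)-alkylidene compound (exocyclic C3=C(CH3)CH2OTBDPS, CH2O cis to C2) | CC(C)=CCC/C(C)=C/CC/C(C)=C/CC[C@@]1(CO[Si]2(C(C)(C)C)C(C)(C)C)[C@H](CC=C)/C(=C(/C)CO[Si](c3ccccc3)(c3ccccc3)C(C)(C)C)CC[C@]1(C)O2 | intermediate
21 | B-alkyl-9-borabicyclo[3.3.1]nonane from 20 (boron on the terminal carbon of the former allyl group) | CC(C)=CCC/C(C)=C/CC/C(C)=C/CC[C@@]1(CO[Si]2(C(C)(C)C)C(C)(C)C)[C@H](CCCB3C4CCCC3CCC4)/C(=C(/C)CO[Si](c3ccccc3)(c3ccccc3)C(C)(C)C)CC[C@]1(C)O2 | intermediate
22 | primary alcohol (3-hydroxypropyl on C2; silylene and TBDPS still in place) | CC(C)=CCC/C(C)=C/CC/C(C)=C/CC[C@@]1(CO[Si]2(C(C)(C)C)C(C)(C)C)[C@H](CCCO)/C(=C(/C)CO[Si](c3ccccc3)(c3ccccc3)C(C)(C)C)CC[C@]1(C)O2 | intermediate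
23 | (2Z)-2-[(2R,3S,4S)-4-hydroxy-3-(hydroxymethyl)-2-(3-hydroxypropyl)-4-methyl-3-[(3E,7E)-4,8,12-trimethyltrideca-3,7,11-trien-1-yl]cyclohexylidene]propan-1-ol | CC(C)=CCC/C(C)=C/CC/C(C)=C/CC[C@@]1(CO)[C@H](CCCO)/C(=C(/C)CO)CC[C@]1(C)O | intermediate
24 | (2Z)-2-[(2R,3S,4S)-4-hydroxy-3-(hydroxymethyl)-2-(3-hydroxypropyl)-4-methyl-3-[(3E,7E)-4,8,12-trimethyltrideca-3,7,11-trien-1-yl]cyclohexylidene]propanal | CC(C)=CCC/C(C)=C/CC/C(C)=C/CC[C@@]1(CO)[C@H](CCCO)/C(=C(/C)C=O)CC[C@]1(C)O | target

**Step count and risks**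
Total: 14 steps. Longest linear sequence: 13 steps (3 → 4 → 9 → 13 → … → 24; the farnesylacetone branch joins at step 4).

Step 6 is the riskiest. The developing cationic centre at C1 may be intercepted by the nearby 2-propenyl or allyl π bond, or the unsubstituted ring bond may migrate instead of C6–C2. The fallback sets out from epoxy alcohol 14, whose tertiary hydroxyl is silylated (Me3SiOTf, 2,6-lutidine) to the trimethylsilyl ether of 14 F1. This epoxy silyl ether is rearranged with TiCl4 in CH2Cl2 at −78 °C, where the silyloxy group pushes the anti-periplanar ring bond in a more concerted, less cationic 1,2-shift. Aqueous work-up removes the silyl group and the route is rejoined at hydroxy ketone 15.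

Step 7 may fail through poor facial selectivity of methyl addition at the hindered ketone, or through retro-aldol loss of formaldehyde from the β-alkoxide. The fallback sets out from hydroxy ketone 15 and replaces nucleophilic addition by an oxygen delivery directed from the neighbouring hydroxymethyl group. Wittig methylenation (Ph3PCH3Br, KOt-Bu) should give the exocyclic methylene compound F2. Homoallylic-hydroxyl-directed epoxidation (VO(acac)2, t-BuOOH) should give the spiro-epoxide F3 with oxygen cis to CH2OH. Hydride opening at the CH2 terminus with LiBHEt3 returns to diol 16.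

Step 4 may fail through incomplete formation of the hindered alkenyl metal, or through enolisation of the ketone followed by β-elimination of the silyloxy group. The fallback sets out from ketone 9 and adds the small reagent isopropenylmagnesium bromide with CeCl3 to give the isopropenyl carbinol F4. Alkoxide-directed metalation of its allylic methyl group (n-BuLi, KOt-Bu) and alkylation with (2E,6E)-farnesyl bromide then builds the side chain after the addition and returns to allylic alcohol 13.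

**Further compounds**
F1 | step 6 | trimethylsilyl ether of epoxy alcohol 14 (tertiary O–SiMe3) | CC(C)=CCC/C(C)=C/CC/C(C)=C/CC[C@@]1(CO1)[C@@]2(O[Si](C)(C)C)[C@H](CC=C)[C@@H](C(=C)CO[Si](c3ccccc3)(c3ccccc3)C(C)(C)C)[C@H](O[Si](C)(C)C(C)(C)C)C2
F2 | step 7 | exocyclic methylene compound from 15 (C6=CH2, free CH2OH) | CC(C)=CCC/C(C)=C/CC/C(C)=C/CC[C@@]1(CO)[C@H](CC=C)[C@@H](C(=C)CO[Si](c2ccccc2)(c2ccccc2)C(C)(C)C)[C@H](O[Si](C)(C)C(C)(C)C)CC1=C
F3 | step 7 | spiro-epoxide at C6 with oxygen cis to CH2OH | CC(C)=CCC/C(C)=C/CC/C(C)=C/CC[C@@]1(CO)[C@H](CC=C)[C@@H](C(=C)CO[Si](c2ccccc2)(c2ccccc2)C(C)(C)C)[C@H](O[Si](C)(C)C(C)(C)C)C[C@@]13CO3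
F4 | step 4 | (1S,2R,3S,4R)-2-allyl-4-(TBS-oxy)-3-[3-(TBDPS-oxy)prop-1-en-2-yl]-1-(prop-1-en-2-yl)cyclopentan-1-ol | CC(=C)[C@@]1(O)[C@H](CC=C)[C@@H](C(=C)CO[Si](c2ccccc2)(c2ccccc2)C(C)(C)C)[C@H](O[Si](C)(C)C(C)(C)C)C1
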